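**Retrosynthetic overview**

- The axial allylic C–Br bond comes from SN2 inversion of an equatorial allylic alcohol, itself made by axial hydride delivery to an α-methylene ketone.
- The C–O bond at that allylic ring carbon (the future C–Br site) is the key bond: it forms in the [2,3]-sigmatropic rearrangement of an allylseleninic acid (SeO2 ene/[2,3] sequence) on an exocyclic alkene.
- The only ring, with its equatorial neopentyl bromide, comes from a bromonium-initiated cation–olefin cyclisation of an acyclic triene acetate.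
- The triene acetate is the acetate of natural (3S,6E)-nerolidol, which supplies the tertiary carbinol stereocentre unchanged.

Assumption: (3S,6E)-(+)-nerolidol, the natural enantiomer, is bought in high enantiomeric purity.

**Route**

Step 1
Reactants: 1 (3S,6E)-nerolidol
Product: 2 (3S,6E)-3,7,11-trimethyldodeca-1,6,10-trien-3-yl acetate (nerolidyl acetate)
Conditions: Ac2O, Et3N, 4-(dimethylamino)pyridine (cat.), CH2Cl2, rt
Reagents that add atoms: acetic anhydride, CC(=O)OC(C)=O
Why: Steglich-type nucleophile-catalysed acylation of the tertiary allylic alcohol leaves the bought stereocentre untouched and masks the hydroxyl so that it cannot trap the cyclisation cation as a bicyclic ether.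

Step 2
Reactants: 2 (3S,6E)-nerolidyl acetate
Product: 3 (3S)-5-[(1R,3S)-3-bromo-2,2-dimethyl-6-methylidenecyclohexyl]-3-methylpent-1-en-3-yl acetate
Conditions: Et2SBr·SbCl5Br (1.1 equiv), MeNO2, −25 °C, 5 min; then aq. Na2SO3/NaHCO3
Reagents that add atoms: bromodiethylsulfonium bromopentachloroantimonate, CC[S+](Br)CC.Br[Sb-](Cl)(Cl)(Cl)(Cl)Cl
Why: Bromonium-initiated cation–olefin cyclisation through a chair transition state places Br and the side chain cis-diequatorial and proton loss from the former C7 methyl gives the exocyclic alkene, but the remote acetoxy stereocentre gives no facial bias, so 3 forms with an equal amount of its (1S,3R) ring diastereomer and with the endocyclic alkene isomer and is separated from them on AgNO3–SiO2 and by preparative HPLC.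

Step 3
Reactants: 3 cyclised acetate
Product: 6 (3S)-5-[(1R,3S,5S)-3-bromo-5-hydroxy-2,2-dimethyl-6-methylidenecyclohexyl]-3-methylpent-1-en-3-yl acetate (axial 5-OH), via allylseleninic acid 4 (not isolated), via divalent selenium ester 5 (not isolated)
Conditions: SeO2 (0.5 equiv), t-BuOOH (3 equiv), CH2Cl2, 0 °C to rt
Reagents that add atoms: selenium dioxide, O=[Se]=O; tert-butyl hydroperoxide, CC(C)(C)OO
Why: In this Sharpless–Umbreit SeO2 allylic oxidation the ene reaction at the exocyclic CH2 removes the axial hydrogen of the ring CH2 (preferred over the hindered methine) to give 4, and its [2,3]-sigmatropic rearrangement restores the exocyclic alkene and forms the C–O bond on the same axial face, so hydrolysis of 5 gives the 5S alcohol while t-BuOOH reoxidises selenium.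

Step 4
Reactants: 6 axial allylic alcohol
Product: 7 (3S)-5-[(1R,3S)-3-bromo-2,2-dimethyl-6-methylidene-5-oxocyclohexyl]-3-methylpent-1-en-3-yl acetate
Conditions: Dess–Martin periodinane, NaHCO3, CH2Cl2, 0 °C to rt
Reagents that add atoms: none
Why: Buffered Dess–Martin oxidation converts the secondary allylic alcohol into the α-methylene ketone without touching the tertiary acetate, the alkenes or the neopentyl bromide, which removes the axial carbinol configuration so that it can be reset equatorial.

Step 5
Reactants: 7 α-methylene ketone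
Product: 9 (1R,3R,5S)-5-bromo-3-[(3S)-3-hydroxy-3-methylpent-4-en-1-yl]-4,4-dimethyl-2-methylidenecyclohexan-1-ol, via hydroxy acetate 8 (not isolated)
Conditions: NaBH4, CeCl3·7H2O, MeOH, −78 °C; then K2CO3, MeOH, rt to 40 °C
Reagents that add atoms: none
Why: In this Luche 1,2-reduction the small hydride attacks the conformationally locked ketone (side chain and Br equatorial) along the axial trajectory to give the equatorial 1R alcohol 8 without conjugate reduction, and carbonate-mediated methanolysis then removes the tertiary acetate.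

Step 6
Reactants: 9 diol
Product: 11 (3S)-5-[(1S,3S,5S)-3,5-dibromo-2,2-dimethyl-6-methylidenecyclohexyl]-3-methylpent-1-en-3-ol (target), via alkoxyphosphonium bromide 10 (not isolated)
Conditions: CBr4 (1.3 equiv), PPh3 (1.5 equiv), 2,6-lutidine, CH2Cl2, −20 to 0 °C
Reagents that add atoms: carbon tetrabromide, BrC(Br)(Br)Br; triphenylphosphine, c1ccc(cc1)P(c1ccccc1)c1ccccc1 (held only in 10)
Why: In this Appel reaction only the secondary allylic alcohol is activated (the tertiary one is too hindered), and because the equatorial C–O bond of 10 is orthogonal to the exocyclic π system, SN2′ and ionisation are disfavoured and bromide displaces it by SN2 with inversion to give the axial 5S bromide.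

**Compound list**

1 | (3S,6E)-nerolidol, (3S,6E)-3,7,11-trimethyldodeca-1,6,10-trien-3-ol | C=C[C@@](C)(O)CC/C=C(\C)CCC=C(C)C | starting material
2 | (3S,6E)-3,7,11-trimethyldodeca-1,6,10-trien-3-yl acetate | C=C[C@@](C)(OC(C)=O)CC/C=C(\C)CCC=C(C)C | intermediate
3 | (3S)-5-[(1R,3S)-3-bromo-2,2-dimethyl-6-methylidenecyclohexyl]-3-methylpent-1-en-3-yl acetate | C=C[C@@](C)(OC(C)=O)CC[C@@H]1C(=C)CC[C@H](Br)C1(C)C | intermediate
4 | {(4S,6R)-6-[(3S)-3-acetoxy-3-methylpent-4-en-1-yl]-4-bromo-5,5-dimethylcyclohex-1-en-1-yl}methaneseleninic acid | C=C[C@@](C)(OC(C)=O)CC[C@@H]1C(C[Se](=O)O)=CC[C@H](Br)C1(C)C | intermediate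
5 | (1S,3R,5S)-3-[(3S)-3-acetoxy-3-methylpent-4-en-1-yl]-5-bromo-4,4-dimethyl-2-methylidenecyclohexyl hydrogen selenoxylate (R–O–Se–OH) | C=C[C@@](C)(OC(C)=O)CC[C@@H]1C(=C)[C@@H](O[Se]O)C[C@H](Br)C1(C)C | intermediate
6 | (3S)-5-[(1R,3S,5S)-3-bromo-5-hydroxy-2,2-dimethyl-6-methylidenecyclohexyl]-3-methylpent-1-en-3-yl acetate | C=C[C@@](C)(OC(C)=O)CC[C@@H]1C(=C)[C@@H](O)C[C@H](Br)C1(C)C | intermediate
7 | (3S)-5-[(1R,3S)-3-bromo-2,2-dimethyl-6-methylidene-5-oxocyclohexyl]-3-methylpent-1-en-3-yl acetate | C=C[C@@](C)(OC(C)=O)CC[C@@H]1C(=C)C(=O)C[C@H](Br)C1(C)C | intermediate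
8 | (3S)-5-[(1R,3S,5R)-3-bromo-5-hydroxy-2,2-dimethyl-6-methylidenecyclohexyl]-3-methylpent-1-en-3-yl acetate | C=C[C@@](C)(OC(C)=O)CC[C@@H]1C(=C)[C@H](O)C[C@H](Br)C1(C)C | intermediate
9 | (1R,3R,5S)-5-bromo-3-[(3S)-3-hydroxy-3-methylpent-4-en-1-yl]-4,4-dimethyl-2-methylidenecyclohexan-1-ol | C=C[C@@](C)(O)CC[C@@H]1C(=C)[C@H](O)C[C@H](Br)C1(C)C | intermediate
10 | {[(1R,3R,5S)-5-bromo-3-[(3S)-3-hydroxy-3-methylpent-4-en-1-yl]-4,4-dimethyl-2-methylidenecyclohexyl]oxy}(triphenyl)phosphonium bromide | C=C[C@@](C)(O)CC[C@@H]1C(=C)[C@H](O[P+](c2ccccc2)(c2ccccc2)c2ccccc2)C[C@H](Br)C1(C)C.[Br-] | intermediate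
11 | (3S)-5-[(1S,3S,5S)-3,5-dibromo-2,2-dimethyl-6-methylidenecyclohexyl]-3-methylpent-1-en-3-ol | C=C[C@@](C)(O)CC[C@@H]1C(=C)[C@@H](Br)C[C@H](Br)C1(C)C | target

**Step count**

Total steps: 6. Longest linear sequence: 6.

**Steps most likely to fail**

Step 2. The cyclisation gives exocyclic and endocyclic alkene isomers, the tertiary allylic acetate is acid-sensitive, and the remote stereocentre does not bias the ring sense, so at most half of the cyclised material has the right ring configuration and an HPLC separation is needed. Fallback, setting out from 2 and returning at 3: a mercury-mediated cyclisation in place of direct bromonium chemistry. Hg(OSO2CF3)2·PhNMe2 in MeNO2 at −20 °C closes the ring under milder, exo-olefin-selective conditions. Aqueous NaBr then gives the organomercury bromide (3S)-5-[(1R,3S)-3-(bromomercurio)-2,2-dimethyl-6-methylidenecyclohexyl]-3-methylpent-1-en-3-yl acetate F1. Brominative demercuration (Br2, LiBr, pyridine, O2, 0 °C, predominant retention) gives 3; the two alkenes are at risk from Br2, and the ring diastereomers are still separated as before.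

Step 6. The product is an axial allylic bromide aligned with the alkene, so SN2′ attack or isomerisation to the primary allylic bromide can compete. Fallback, setting out from 3 and returning at 11: bromine is delivered by a selenium-mediated [2,3] shift instead of by substitution of an alcohol. K2CO3 in MeOH converts 3 into (3S)-5-[(1R,3S)-3-bromo-2,2-dimethyl-6-methylidenecyclohexyl]-3-methylpent-1-en-3-ol F4. PhSeBr and N-bromosuccinimide in CH2Cl2 with pyridine give, by addition and loss of HBr, the allylic selenide (3S)-5-[(1R,5S)-5-bromo-6,6-dimethyl-2-(phenylselanylmethyl)cyclohex-2-en-1-yl]-3-methylpent-1-en-3-ol F5. Its Se-brominated form transfers bromine to the ring carbon on the axial face and regenerates the exocyclic alkene, giving 11 directly. This is precedented for chlorine (Sharpless–Hori) but not, to my knowledge, for bromine.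

Step 3. The ene step may also attack the ring methine, and over-oxidation or rearrangement of the allylic acetate is possible. Fallback, setting out from 3 and returning at 6: sulfenylation followed by a Mislow–Evans rearrangement. PhSCl in CH2Cl2 at −78 °C, then Et3N, gives the allylic sulfide (3S)-5-[(1R,5S)-5-bromo-6,6-dimethyl-2-(phenylsulfanylmethyl)cyclohex-2-en-1-yl]-3-methylpent-1-en-3-yl acetate F2. mCPBA (1 equiv, −78 °C) gives the sulfoxide (3S)-5-[(1R,5S)-5-bromo-6,6-dimethyl-2-(phenylsulfinylmethyl)cyclohex-2-en-1-yl]-3-methylpent-1-en-3-yl acetate F3 as both sulfur epimers. Et2NH in MeOH at rt then drives the [2,3]-sigmatropic sulfoxide–sulfenate rearrangement and cleaves the sulfenate to give 6.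

**Further compounds**

F1 | step 2 | (3S)-5-[(1R,3S)-3-(bromomercurio)-2,2-dimethyl-6-methylidenecyclohexyl]-3-methylpent-1-en-3-yl acetate | C=C[C@@](C)(OC(C)=O)CC[C@@H]1C(=C)CC[C@H]([Hg]Br)C1(C)C
F2 | step 3 | (3S)-5-[(1R,5S)-5-bromo-6,6-dimethyl-2-(phenylsulfanylmethyl)cyclohex-2-en-1-yl]-3-methylpent-1-en-3-yl acetate | C=C[C@@](C)(OC(C)=O)CC[C@@H]1C(CSc2ccccc2)=CC[C@H](Br)C1(C)C
F3 | step 3 | (3S)-5-[(1R,5S)-5-bromo-6,6-dimethyl-2-(phenylsulfinylmethyl)cyclohex-2-en-1-yl]-3-methylpent-1-en-3-yl acetate (both sulfur epimers) | C=C[C@@](C)(OC(C)=O)CC[C@@H]1C(CS(=O)c2ccccc2)=CC[C@H](Br)C1(C)C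
F4 | step 6 | (3S)-5-[(1R,3S)-3-bromo-2,2-dimethyl-6-methylidenecyclohexyl]-3-methylpent-1-en-3-ol | C=C[C@@](C)(O)CC[C@@H]1C(=C)CC[C@H](Br)C1(C)C
F5 | step 6 | (3S)-5-[(1R,5S)-5-bromo-6,6-dimethyl-2-(phenylselanylmethyl)cyclohex-2-en-1-yl]-3-methylpent-1-en-3-ol | C=C[C@@](C)(O)CC[C@@H]1C(C[Se]c2ccccc2)=CC[C@H](Br)C1(C)C
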